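**Retrosynthetic overview**
1. Target 13 comes from 12 by hydrogenolysis of three O‑benzyl groups.
2. The 8‑OMe group comes from late‑stage C8–H oxidation of the intact flavonol 9 (Elbs persulfate, para to the only free phenol, 5‑OH), then selective 8‑O‑methylation. This avoids a regiodefined tetra‑oxygenated A‑ring building block.
3. Ring C comes from a one‑step Mentzer‑type thermal annulation of unprotected, symmetric phloroglucinol 5 with the α‑benzyloxy aroylacetate 4. It forms C4–C4a and O1–C2 and brings in the 3‑oxygen, replacing the usual chalcone/Algar–Flynn–Oyamada route (C2–C3).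
4. Keto ester 4 comes from a crossed Claisen condensation of aryl ester 2 (from 1) with methyl benzyloxyacetate 3.
5. Ring order: rings A (5) and B (1) are bought; ring C is the only ring formed (step 3).

Assumption: the target SMILES has no stereocentre or stereogenic axis, so the compound is achiral and "single enantiomer" needs no stereocontrol; 1, 3 and 5 are taken as commercial.

**Step 1**
Reactants: 1 methyl 3-hydroxy-4,5-dimethoxybenzoate
Product: 2 methyl 3-(benzyloxy)-4,5-dimethoxybenzoate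
Conditions: BnBr (1.2 equiv), K2CO3 (2 equiv), DMF, 60 °C
Reagents that add atoms: benzyl bromide, BrCc1ccccc1
Why: Williamson ether synthesis on the only free phenol gives a benzyl ether that tolerates the later base, heat and persulfate steps and is removed by hydrogenolysis at the end.

**Step 2**
Reactants: 2 methyl 3-(benzyloxy)-4,5-dimethoxybenzoate; 3 methyl 2-(benzyloxy)acetate
Product: 4 methyl 2-(benzyloxy)-3-[3-(benzyloxy)-4,5-dimethoxyphenyl]-3-oxopropanoate
Conditions: NaH (2.5 equiv), cat. MeOH, THF, reflux, slow addition of 3 (1.5 equiv); then 1 M HCl, 0 °C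
Reagents that add atoms: none
Why: Crossed Claisen condensation of a non‑enolisable aryl ester with an enolisable alkoxyacetate is driven by irreversible deprotonation of the β‑keto ester, the matched methyl esters prevent ester scrambling, and the racemic, enolisable α‑carbon becomes sp2 in step 3.

**Step 3**
Reactants: 4 methyl 2-(benzyloxy)-3-[3-(benzyloxy)-4,5-dimethoxyphenyl]-3-oxopropanoate; 5 phloroglucinol (benzene-1,3,5-triol)
Product: 8 3-(benzyloxy)-2-[3-(benzyloxy)-4,5-dimethoxyphenyl]-5,7-dihydroxy-4H-chromen-4-one, via α-oxoketene 6 (not isolated), via 2-acylphloroglucinol diketone 7 (not isolated)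
Conditions: 5 (1.5 equiv), neat melt, N2 sweep, microwave, 240 °C, 10 min
Reagents that add atoms: none
Why: Proposed new method: thermal loss of methanol from 4 gives α‑oxoketene 6, which acylates the electron‑rich, threefold‑symmetric phloroglucinol (reversible O‑acylation funnels to C‑acylation) to diketone 7, whose ortho‑OH adds to the aryl ketone and dehydrates to the γ‑pyrone, so only one regioisomer can form and no acid is present to divert to a Pechmann coumarin; the closest known reaction is the Mentzer (Simonis‑type) pyrone synthesis of 5,7‑dihydroxyflavones from phloroglucinol and alkyl aroylacetates under solvent‑free heating, extended here to an α‑benzyloxy keto ester that keeps the α‑H needed for ketene formation.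

**Step 4**
Reactants: 8 3-(benzyloxy)-2-[3-(benzyloxy)-4,5-dimethoxyphenyl]-5,7-dihydroxy-4H-chromen-4-one
Product: 9 3,7-bis(benzyloxy)-2-[3-(benzyloxy)-4,5-dimethoxyphenyl]-5-hydroxy-4H-chromen-4-one
Conditions: BnBr (1.1 equiv), K2CO3 (1.5 equiv), acetone, reflux
Reagents that add atoms: benzyl bromide, BrCc1ccccc1
Why: Regioselective Williamson etherification works because 7‑OH is the acidic vinylogous‑acid phenol while 5‑OH is hydrogen‑bonded to C4=O and stays free to direct step 5.

**Step 5**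
Reactants: 9 3,7-bis(benzyloxy)-2-[3-(benzyloxy)-4,5-dimethoxyphenyl]-5-hydroxy-4H-chromen-4-one
Product: 11 3,7-bis(benzyloxy)-2-[3-(benzyloxy)-4,5-dimethoxyphenyl]-5,8-dihydroxy-4H-chromen-4-one, via potassium C8 sulfate ester 10 (not isolated)
Conditions: K2S2O8 (1.5 equiv), aq KOH, pyridine, 15 °C, 24 h; acidify to pH 5 and recover unreacted 9; then 2 M HCl, Na2SO3, 90 °C, 30 min
Reagents that add atoms: potassium peroxodisulfate, [K+].[K+].[O-]S(=O)(=O)OOS(=O)(=O)[O-]
Why: Elbs persulfate oxidation, in which the 5‑phenoxide (the only free phenol) attacks the peroxide oxygen through its para carbon C8 to give aryl sulfate 10 that dilute acid hydrolyses to the quinol, is the known way to convert 5‑hydroxy‑3,7‑dialkoxyflavones into their 8‑hydroxy derivatives, and benzyl ethers survive cold alkaline persulfate.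

**Step 6**
Reactants: 11 3,7-bis(benzyloxy)-2-[3-(benzyloxy)-4,5-dimethoxyphenyl]-5,8-dihydroxy-4H-chromen-4-one
Product: 12 3,7-bis(benzyloxy)-2-[3-(benzyloxy)-4,5-dimethoxyphenyl]-5-hydroxy-8-methoxy-4H-chromen-4-one
Conditions: MeI (1.1 equiv), K2CO3 (1.2 equiv), degassed acetone, N2, rt to 40 °C
Reagents that add atoms: iodomethane, CI
Why: Selective Williamson O‑methylation takes the free, more acidic 8‑OH, while the chelated 5‑OH does not react with one equivalent of MeI under mild carbonate conditions and N2 keeps the quinol from oxidising to the 5,8‑quinone.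

**Step 7**
Reactants: 12 3,7-bis(benzyloxy)-2-[3-(benzyloxy)-4,5-dimethoxyphenyl]-5-hydroxy-8-methoxy-4H-chromen-4-one
Product: 13 3,5,7-trihydroxy-2-(3-hydroxy-4,5-dimethoxyphenyl)-8-methoxy-4H-chromen-4-one (target)
Conditions: H2 (1 atm), 10% Pd/C, EtOAc–MeOH, rt
Reagents that add atoms: none
Why: Catalytic hydrogenolysis cleaves the three benzyl ethers (3‑O, 7‑O, 3'‑O) while methyl ethers and the flavonol C2=C3 bond are inert at 1 atm and room temperature, and no stereocentre exists to be set or scrambled.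

**Compound list**
1 | methyl 3-hydroxy-4,5-dimethoxybenzoate | COC(=O)c1cc(O)c(OC)c(OC)c1 | starting material
2 | methyl 3-(benzyloxy)-4,5-dimethoxybenzoate | COC(=O)c1cc(OCc2ccccc2)c(OC)c(OC)c1 | intermediate
3 | methyl 2-(benzyloxy)acetate | COC(=O)COCc1ccccc1 | starting material
4 | methyl 2-(benzyloxy)-3-[3-(benzyloxy)-4,5-dimethoxyphenyl]-3-oxopropanoate (racemic, enolisable α‑carbon) | COC(=O)C(OCc1ccccc1)C(=O)c1cc(OCc2ccccc2)c(OC)c(OC)c1 | intermediate
5 | phloroglucinol (benzene-1,3,5-triol) | Oc1cc(O)cc(O)c1 | starting material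
6 | α-oxoketene: 2-(benzyloxy)-3-[3-(benzyloxy)-4,5-dimethoxyphenyl]-3-oxoprop-1-en-1-one | O=C=C(OCc1ccccc1)C(=O)c1cc(OCc2ccccc2)c(OC)c(OC)c1 | intermediate (not isolated)
7 | 2-acylphloroglucinol diketone: 2-(benzyloxy)-1-[3-(benzyloxy)-4,5-dimethoxyphenyl]-3-(2,4,6-trihydroxyphenyl)propane-1,3-dione | O=C(c1c(O)cc(O)cc1O)C(OCc1ccccc1)C(=O)c1cc(OCc2ccccc2)c(OC)c(OC)c1 | intermediate (not isolated)
8 | 3-(benzyloxy)-2-[3-(benzyloxy)-4,5-dimethoxyphenyl]-5,7-dihydroxy-4H-chromen-4-one | COc1cc(-c2oc3cc(O)cc(O)c3c(=O)c2OCc2ccccc2)cc(OCc2ccccc2)c1OC | intermediate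
9 | 3,7-bis(benzyloxy)-2-[3-(benzyloxy)-4,5-dimethoxyphenyl]-5-hydroxy-4H-chromen-4-one | COc1cc(-c2oc3cc(OCc4ccccc4)cc(O)c3c(=O)c2OCc2ccccc2)cc(OCc2ccccc2)c1OC | intermediate
10 | potassium C8 sulfate ester: potassium 3,7-bis(benzyloxy)-2-[3-(benzyloxy)-4,5-dimethoxyphenyl]-5-hydroxy-4-oxo-4H-chromen-8-yl sulfate | COc1cc(-c2oc3c(OS(=O)(=O)[O-])c(OCc4ccccc4)cc(O)c3c(=O)c2OCc2ccccc2)cc(OCc2ccccc2)c1OC.[K+] | intermediate (not isolated)
11 | 3,7-bis(benzyloxy)-2-[3-(benzyloxy)-4,5-dimethoxyphenyl]-5,8-dihydroxy-4H-chromen-4-one | COc1cc(-c2oc3c(O)c(OCc4ccccc4)cc(O)c3c(=O)c2OCc2ccccc2)cc(OCc2ccccc2)c1OC | intermediate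
12 | 3,7-bis(benzyloxy)-2-[3-(benzyloxy)-4,5-dimethoxyphenyl]-5-hydroxy-8-methoxy-4H-chromen-4-one | COc1cc(-c2oc3c(OC)c(OCc4ccccc4)cc(O)c3c(=O)c2OCc2ccccc2)cc(OCc2ccccc2)c1OC | intermediate
13 | 3,5,7-trihydroxy-2-(3-hydroxy-4,5-dimethoxyphenyl)-8-methoxy-4H-chromen-4-one | COc1cc(-c2oc3c(OC)c(O)cc(O)c3c(=O)c2O)cc(O)c1OC | target

**Totals**
Total step count: 7. Longest linear sequence: 7 steps (1 → 2 → 4 → 8 → 9 → 11 → 12 → 13).

**Three steps most likely to fail**

Step 3 (Mentzer annulation with an α‑benzyloxy keto ester). The risk is loss or migration of a benzyl group at 240 °C, or coumarin formation. The fallback builds ring C by the Allan–Robinson route and sets out from phloroglucinol 5 and ester 2. Hoesch acylation of 5 with benzyloxyacetonitrile (ZnCl2, HCl gas, Et2O, 0 °C; then water, reflux) gives 2-(benzyloxy)-1-(2,4,6-trihydroxyphenyl)ethan-1-one F1. Saponification of 2 (LiOH, THF–H2O) gives 3-(benzyloxy)-4,5-dimethoxybenzoic acid F2, which DCC (0.5 equiv, CH2Cl2) converts into 3-(benzyloxy)-4,5-dimethoxybenzoic anhydride F3. Heating F1 with F3 and the potassium salt of F2 at 160–170 °C, then KOH in aqueous EtOH at reflux to cleave the O‑aroyl esters, gives the 3‑benzyloxyflavonol; the route is rejoined at 8.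

Step 5 (Elbs oxidation). The risk is low conversion or over‑oxidation to the 5,8‑quinone. The fallback replaces phenoxide/peroxide chemistry by electrophilic halogenation and copper‑catalysed C–O coupling, and sets out from 9. Benzylation of the chelated 5‑OH (BnBr, K2CO3, DMF, 80 °C) gives 3,5,7-tris(benzyloxy)-2-[3-(benzyloxy)-4,5-dimethoxyphenyl]-4H-chromen-4-one F4. Iodination (NIS, cat. TFA, MeCN, 0 °C to rt) goes to C8, para to the 5‑alkoxy group, and gives 3,5,7-tris(benzyloxy)-2-[3-(benzyloxy)-4,5-dimethoxyphenyl]-8-iodo-4H-chromen-4-one F5. Ullmann‑type methoxylation (CuI, 3,4,7,8‑tetramethyl‑1,10‑phenanthroline, Cs2CO3, MeOH–toluene, 110 °C) gives 3,5,7-tris(benzyloxy)-2-[3-(benzyloxy)-4,5-dimethoxyphenyl]-8-methoxy-4H-chromen-4-one F6. Hydrogenolysis of F6 under the step 7 conditions rejoins the route at 13.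

Step 2 (crossed Claisen). The risk is self‑condensation of 3 outcompeting acylation by the electron‑rich ester 2. The fallback installs the α‑oxygen by carbenoid O–H insertion and sets out from 2. Claisen condensation of 2 with excess methyl acetate (NaH, THF, reflux) gives methyl 3-[3-(benzyloxy)-4,5-dimethoxyphenyl]-3-oxopropanoate F7. Diazo transfer (4‑acetamidobenzenesulfonyl azide, Et3N, MeCN) gives methyl 2-diazo-3-[3-(benzyloxy)-4,5-dimethoxyphenyl]-3-oxopropanoate F8. Rh2(OAc)4 (1 mol%) with benzyl alcohol (1.5 equiv) in CH2Cl2 at 40 °C inserts the carbenoid into the O–H bond and rejoins the route at 4.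

**Further compounds**
F1 | step 3 | 2-(benzyloxy)-1-(2,4,6-trihydroxyphenyl)ethan-1-one | O=C(COCc1ccccc1)c1c(O)cc(O)cc1O
F2 | step 3 | 3-(benzyloxy)-4,5-dimethoxybenzoic acid | COc1cc(C(=O)O)cc(OCc2ccccc2)c1OC
F3 | step 3 | 3-(benzyloxy)-4,5-dimethoxybenzoic anhydride | COc1cc(C(=O)OC(=O)c2cc(OC)c(OC)c(OCc3ccccc3)c2)cc(OCc2ccccc2)c1OC
F4 | step 5 | 3,5,7-tris(benzyloxy)-2-[3-(benzyloxy)-4,5-dimethoxyphenyl]-4H-chromen-4-one | COc1cc(-c2oc3cc(OCc4ccccc4)cc(OCc4ccccc4)c3c(=O)c2OCc2ccccc2)cc(OCc2ccccc2)c1OC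
F5 | step 5 | 3,5,7-tris(benzyloxy)-2-[3-(benzyloxy)-4,5-dimethoxyphenyl]-8-iodo-4H-chromen-4-one | COc1cc(-c2oc3c(I)c(OCc4ccccc4)cc(OCc4ccccc4)c3c(=O)c2OCc2ccccc2)cc(OCc2ccccc2)c1OC
F6 | step 5 | 3,5,7-tris(benzyloxy)-2-[3-(benzyloxy)-4,5-dimethoxyphenyl]-8-methoxy-4H-chromen-4-one | COc1cc(-c2oc3c(OC)c(OCc4ccccc4)cc(OCc4ccccc4)c3c(=O)c2OCc2ccccc2)cc(OCc2ccccc2)c1OC
F7 | step 2 | methyl 3-[3-(benzyloxy)-4,5-dimethoxyphenyl]-3-oxopropanoate | COC(=O)CC(=O)c1cc(OCc2ccccc2)c(OC)c(OC)c1
F8 | step 2 | methyl 2-diazo-3-[3-(benzyloxy)-4,5-dimethoxyphenyl]-3-oxopropanoate | COC(=O)C(=[N+]=[N-])C(=O)c1cc(OCc2ccccc2)c(OC)c(OC)c1
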